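**Plan**

- Retrosynthesis: the five benzyl ethers come off last. Before that the flavanone heterocycle is cut at two bonds at once, O1–C8a and C4–C4a. This leaves 3,5-bis(benzyloxy)benzyne and an (S)-β-silyloxy ester that already holds O1, C2, C3, C4 and the whole kaempferol half.
- The β-oxy ester goes back through a β-keto ester to an aryl aldehyde. The diaryl ether is cut by SNAr into tri-O-benzylkaempferol and 4-fluorobenzaldehyde, and the flavonol goes back to a chalcone.
- Forward: chalcone, flavone, 3-hydroxylation, diaryl ether, two-carbon chain and carbinol. Then the pyranone ring of the flavanone half is closed onto its ring A, which arrives as the aryne, and hydrogenolysis follows.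
- Enabling feature: ring A of the flavanone is a phloroglucinol ring whose neighbouring carbons C8a and C4a carry O1 and the C4 carbonyl, with the C5 oxygen beside C4a. This is the ortho-difunctionalisation pattern of a 3,5-dioxygenated benzyne. Its C3 oxygen sends an oxygen nucleophile to C8a and leaves the carbanion at C4a, which is joined through O1–C2–C3 to the ester carbon.
- Stereochemistry: the only stereocenter (C2, S) is set by Noyori–Ikariya transfer hydrogenation of the β-keto ester, and its C–O bond is not broken afterwards.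

Key step: step 10

Remark: ketone 1 and phenol 13 are taken as catalogue compounds; the single stereocenter of the target is C2 of the flavanone half and is S.

**Route**

Step 1
Reactants: 1 1-[2,4-bis(benzyloxy)-6-hydroxyphenyl]ethan-1-one; 2 4-(benzyloxy)benzaldehyde
Product: 3 (E)-1-[2,4-bis(benzyloxy)-6-hydroxyphenyl]-3-[4-(benzyloxy)phenyl]prop-2-en-1-one
Conditions: KOH (50% aq.), EtOH/THF, rt
Reagents that add atoms: none
Why: Claisen–Schmidt condensation of a methyl ketone with a non-enolisable aryl aldehyde; dehydration of the aldol should give the E enone.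

Step 2
Reactants: 3 the chalcone
Product: 4 5,7-bis(benzyloxy)-2-[4-(benzyloxy)phenyl]-4H-chromen-4-one
Conditions: I2 (10 mol%), DMSO, 130 °C
Reagents that add atoms: none
Why: Iodine/DMSO oxidative cyclisation of a 2'-hydroxychalcone (oxa-Michael closure, α-iodination, loss of HI, with DMSO reoxidising iodide) is the standard route to flavones and tolerates benzyl ethers.

Step 3
Reactants: 4 the flavone
Product: 6 5,7-bis(benzyloxy)-2-[4-(benzyloxy)phenyl]-3-hydroxy-4H-chromen-4-one, via flavone 2,3-epoxide 5 (not isolated)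
Conditions: dimethyldioxirane (acetone solution), CH2Cl2, 0 °C to rt; then TsOH·H2O (cat.), CH2Cl2, rt
Reagents that add atoms: dimethyldioxirane, CC1(C)OO1
Why: Dioxirane epoxidation of the flavone C2=C3 bond followed by acid-catalysed epoxide opening and loss of H3 is an established flavone-to-flavonol oxidation; it replaces the Algar–Flynn–Oyamada reaction, which tends to give aurones from 6'-alkoxychalcones, and the epoxide stereocenters vanish on rearomatisation.

Step 4
Reactants: 6 the flavonol; 7 4-fluorobenzaldehyde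
Product: 8 4-({5,7-bis(benzyloxy)-2-[4-(benzyloxy)phenyl]-4-oxo-4H-chromen-3-yl}oxy)benzaldehyde
Conditions: K2CO3, DMF, 100 °C, argon
Reagents that add atoms: none
Why: Nucleophilic aromatic substitution (addition–elimination): the acidic enolic 3-OH is the only free hydroxyl and its potassium salt should displace fluoride para to the formyl group.

Step 5
Reactants: 8 the aldehyde; 9 ethyl diazoacetate
Product: 10 ethyl 3-[4-({5,7-bis(benzyloxy)-2-[4-(benzyloxy)phenyl]-4-oxo-4H-chromen-3-yl}oxy)phenyl]-3-oxopropanoate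
Conditions: NbCl5 (5 mol%), CH2Cl2, rt
Reagents that add atoms: none
Why: Roskamp homologation: Lewis-acid-promoted addition of the diazo ester to the aldehyde, then 1,2-hydride shift with loss of N2, should give the β-keto ester and leave the chromone untouched.

Step 6
Reactants: 10 the β-keto ester
Product: 11 ethyl (3S)-3-[4-({5,7-bis(benzyloxy)-2-[4-(benzyloxy)phenyl]-4-oxo-4H-chromen-3-yl}oxy)phenyl]-3-hydroxypropanoate
Conditions: RuCl(p-cymene)[(S,S)-TsDPEN] (2 mol%), HCO2H/Et3N (5:2), CH2Cl2, 30 °C
Reagents that add atoms: none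
Why: Noyori–Ikariya asymmetric transfer hydrogenation: hydride and proton pass to the aryl ketone through the outer-sphere six-membered transition state with the aryl ring under the p-cymene ligand, so the (S,S) catalyst should give the S carbinol as with other aryl ketones and benzoylacetates, while the electron-rich chromone carbonyl is too poor an acceptor to compete.

Step 7
Reactants: 11 the (S)-β-hydroxy ester
Product: 12 ethyl (3S)-3-[4-({5,7-bis(benzyloxy)-2-[4-(benzyloxy)phenyl]-4-oxo-4H-chromen-3-yl}oxy)phenyl]-3-[(trimethylsilyl)oxy]propanoate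
Conditions: Me3SiCl, imidazole, CH2Cl2, 0 °C; filtration through Et3N-deactivated silica
Reagents that add atoms: chlorotrimethylsilane, C[Si](C)(C)Cl
Why: Routine O-silylation; the silyl ether is the helper for step 10, where fluoride turns it into a proton-free alkoxide, and it leaves the carbinol configuration untouched.

Step 8
Reactants: 13 3,5-bis(benzyloxy)phenol
Product: 14 3,5-bis(benzyloxy)-2-bromophenol
Conditions: N-bromosuccinimide (1.0 equiv), CH2Cl2, −78 °C to rt
Reagents that add atoms: N-bromosuccinimide, O=C1CCC(=O)N1Br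
Why: Electrophilic aromatic bromination; at low temperature in a non-polar solvent the position ortho to the free hydroxyl should be preferred over the more hindered position between the two benzyloxy groups.

Step 9
Reactants: 14 the bromophenol
Product: 17 3,5-bis(benzyloxy)-2-(trimethylsilyl)phenyl trifluoromethanesulfonate, via aryl trimethylsilyl ether 15 (not isolated), via lithium 2-silylphenoxide 16 (not isolated)
Conditions: (Me3Si)2NH, THF, 65 °C, then evaporation; n-BuLi, THF, −78 °C; Tf2O, −78 to 0 °C
Reagents that add atoms: hexamethyldisilazane, C[Si](C)(C)N[Si](C)(C)C; trifluoromethanesulfonic anhydride, O=S(=O)(OS(=O)(=O)C(F)(F)F)C(F)(F)F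
Why: The standard one-flask route to o-silylaryl triflates: O-silylation, bromine–lithium exchange, retro-Brook 1,3-shift of silicon from oxygen to carbon, and triflation of the phenoxide.

Step 10
Reactants: 12 the (S)-β-silyloxy ester; 17 the o-silylaryl triflate
Product: 20 (2S)-5,7-bis(benzyloxy)-2-[4-({5,7-bis(benzyloxy)-2-[4-(benzyloxy)phenyl]-4-oxo-4H-chromen-3-yl}oxy)phenyl]-2,3-dihydro-4H-chromen-4-one, via 3,5-bis(benzyloxy)benzyne 18 (not isolated), via cesium alkoxide 19 (not isolated)
Conditions: 17 (1.5 equiv), CsF (1.5 equiv), MeCN/THF (1:1), 0 °C to rt; pH 7 phosphate buffer quench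
Reagents that add atoms: none
Why: Proposed new method: fluoride strips the trimethylsilyl groups of 12 and 17 side by side, so alkoxide 19 and aryne 18 meet at low concentration; the alkoxide oxygen adds to the aryne carbon remote from the neighbouring benzyloxy group, the resulting aryl anion lies between the new ether oxygen and that benzyloxy group and attacks the ethyl ester in a 6-exo-trig closure, and loss of ethoxide gives the chroman-4-one ring. The closest known reaction type is the fluoride-induced annulation of arynes with salicylate esters to xanthones, where a phenoxide adds and the aryl anion is acylated by the adjacent ester; the extension here is to an aliphatic, silyl-masked β-hydroxy ester. No stereocenter is formed, and the C–O bond of the carbinol carbon set in step 6 is never broken, so its S configuration becomes C2 of the flavanone. The regiochemistry needed (ether oxygen meta and acyl carbon ortho to the benzyloxy group that becomes C5–O) is secured by the inductive effect of the benzyloxy group next to the aryne bond, which directs nucleophiles to the distal aryne carbon. The ethoxide released is meant to be taken up by silicon as ethoxytrimethylsilane, with fluoride kept below the total silyl content, so that no strong base is left to open the flavanone to the chalcone and erode C2.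

Step 11
Reactants: 20 the pentabenzyl ether
Product: 21 (2S)-2-(4-{[5,7-dihydroxy-2-(4-hydroxyphenyl)-4-oxo-4H-chromen-3-yl]oxy}phenyl)-5,7-dihydroxy-2,3-dihydro-4H-chromen-4-one
Conditions: H2 (1 atm), Pd/C (10 wt% Pd), THF/MeOH, rt, stopped at full conversion
Reagents that add atoms: none
Why: Catalytic hydrogenolysis of aryl benzyl ethers under neutral conditions, which should not epimerise C2 (base is avoided) and should leave the diaryl ether and both pyranone rings intact.

**Compound list**

1 | 1-[2,4-bis(benzyloxy)-6-hydroxyphenyl]ethan-1-one | CC(=O)c1c(O)cc(OCc2ccccc2)cc1OCc1ccccc1 | starting material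
2 | 4-(benzyloxy)benzaldehyde | O=Cc1ccc(OCc2ccccc2)cc1 | starting material
3 | (E)-1-[2,4-bis(benzyloxy)-6-hydroxyphenyl]-3-[4-(benzyloxy)phenyl]prop-2-en-1-one | O=C(/C=C/c1ccc(OCc2ccccc2)cc1)c1c(O)cc(OCc2ccccc2)cc1OCc1ccccc1 | intermediate
4 | 5,7-bis(benzyloxy)-2-[4-(benzyloxy)phenyl]-4H-chromen-4-one | O=c1cc(-c2ccc(OCc3ccccc3)cc2)oc2cc(OCc3ccccc3)cc(OCc3ccccc3)c12 | intermediate
5 | 2,3-epoxide of flavone 4 (racemic, not isolated) | O=C1C2OC2(c2ccc(OCc3ccccc3)cc2)Oc2cc(OCc3ccccc3)cc(OCc3ccccc3)c21 | intermediate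
6 | 5,7-bis(benzyloxy)-2-[4-(benzyloxy)phenyl]-3-hydroxy-4H-chromen-4-one (5,7,4'-tri-O-benzylkaempferol) | O=c1c(O)c(-c2ccc(OCc3ccccc3)cc2)oc2cc(OCc3ccccc3)cc(OCc3ccccc3)c12 | intermediate
7 | 4-fluorobenzaldehyde | O=Cc1ccc(F)cc1 | starting material
8 | 4-({5,7-bis(benzyloxy)-2-[4-(benzyloxy)phenyl]-4-oxo-4H-chromen-3-yl}oxy)benzaldehyde | O=Cc1ccc(Oc2c(-c3ccc(OCc4ccccc4)cc3)oc3cc(OCc4ccccc4)cc(OCc4ccccc4)c3c2=O)cc1 | intermediate
9 | ethyl diazoacetate | CCOC(=O)C=[N+]=[N-] | starting material
10 | ethyl 3-[4-({5,7-bis(benzyloxy)-2-[4-(benzyloxy)phenyl]-4-oxo-4H-chromen-3-yl}oxy)phenyl]-3-oxopropanoate | CCOC(=O)CC(=O)c1ccc(Oc2c(-c3ccc(OCc4ccccc4)cc3)oc3cc(OCc4ccccc4)cc(OCc4ccccc4)c3c2=O)cc1 | intermediate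
11 | ethyl (3S)-3-[4-({5,7-bis(benzyloxy)-2-[4-(benzyloxy)phenyl]-4-oxo-4H-chromen-3-yl}oxy)phenyl]-3-hydroxypropanoate | CCOC(=O)C[C@@H](c1ccc(Oc2c(-c3ccc(OCc4ccccc4)cc3)oc3cc(OCc4ccccc4)cc(OCc4ccccc4)c3c2=O)cc1)O | intermediate
12 | ethyl (3S)-3-[4-({5,7-bis(benzyloxy)-2-[4-(benzyloxy)phenyl]-4-oxo-4H-chromen-3-yl}oxy)phenyl]-3-[(trimethylsilyl)oxy]propanoate | CCOC(=O)C[C@@H](c1ccc(Oc2c(-c3ccc(OCc4ccccc4)cc3)oc3cc(OCc4ccccc4)cc(OCc4ccccc4)c3c2=O)cc1)O[Si](C)(C)C | intermediate
13 | 3,5-bis(benzyloxy)phenol | Oc1cc(OCc2ccccc2)cc(OCc2ccccc2)c1 | starting material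
14 | 3,5-bis(benzyloxy)-2-bromophenol | Oc1cc(OCc2ccccc2)cc(OCc2ccccc2)c1Br | intermediate
15 | [3,5-bis(benzyloxy)-2-bromophenoxy]trimethylsilane (not isolated) | C[Si](C)(C)Oc1cc(OCc2ccccc2)cc(OCc2ccccc2)c1Br | intermediate
16 | lithium 3,5-bis(benzyloxy)-2-(trimethylsilyl)phenoxide (not isolated) | [Li+].[O-]c1cc(OCc2ccccc2)cc(OCc2ccccc2)c1[Si](C)(C)C | intermediate
17 | 3,5-bis(benzyloxy)-2-(trimethylsilyl)phenyl trifluoromethanesulfonate | C[Si](C)(C)c1c(OCc2ccccc2)cc(OCc2ccccc2)cc1OS(=O)(=O)C(F)(F)F | intermediate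
18 | 3,5-bis(benzyloxy)benzyne (not isolated) | C1#CC(OCc2ccccc2)=CC(OCc2ccccc2)=C1 | intermediate
19 | cesium (1S)-alkoxide freed from 12 (not isolated) | [Cs+].CCOC(=O)C[C@@H](c1ccc(Oc2c(-c3ccc(OCc4ccccc4)cc3)oc3cc(OCc4ccccc4)cc(OCc4ccccc4)c3c2=O)cc1)[O-] | intermediate
20 | (2S)-5,7-bis(benzyloxy)-2-[4-({5,7-bis(benzyloxy)-2-[4-(benzyloxy)phenyl]-4-oxo-4H-chromen-3-yl}oxy)phenyl]-2,3-dihydro-4H-chromen-4-one | O=C1C[C@@H](c2ccc(Oc3c(-c4ccc(OCc5ccccc5)cc4)oc4cc(OCc5ccccc5)cc(OCc5ccccc5)c4c3=O)cc2)Oc2cc(OCc3ccccc3)cc(OCc3ccccc3)c21 | intermediate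
21 | (2S)-2-(4-{[5,7-dihydroxy-2-(4-hydroxyphenyl)-4-oxo-4H-chromen-3-yl]oxy}phenyl)-5,7-dihydroxy-2,3-dihydro-4H-chromen-4-one | O=C1C[C@@H](c2ccc(Oc3c(-c4ccc(O)cc4)oc4cc(O)cc(O)c4c3=O)cc2)Oc2cc(O)cc(O)c21 | target

**Step count and risks**

Total steps: 11. Longest linear sequence: 9 (steps 1–7, 10, 11).

Steps most likely to fail:

1. Step 10 (proposed new method). Three processes can defeat it:
   - fragmentation of the unmasked alkoxide by retro-aldol cleavage or β-elimination before it is arylated;
   - protonation of the aryl anion, or its abstraction of an α-ester proton, before it acylates;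
   - base-induced opening of the new pyranone ring by the released ethoxide, with loss of configuration at C2.

   Fallback (known reaction types; the two bonds are made one after the other without a free alkoxide): the route is left at β-keto ester 10. Transfer hydrogenation with the enantiomeric catalyst RuCl(p-cymene)[(R,R)-TsDPEN] should give ethyl (3R)-3-[4-({5,7-bis(benzyloxy)-2-[4-(benzyloxy)phenyl]-4-oxo-4H-chromen-3-yl}oxy)phenyl]-3-hydroxypropanoate F1. Mitsunobu etherification of this with phenol 13 (PPh3, diisopropyl azodicarboxylate, toluene, 0 °C) should invert the carbinol carbon and give ethyl (3S)-3-[3,5-bis(benzyloxy)phenoxy]-3-[4-({5,7-bis(benzyloxy)-2-[4-(benzyloxy)phenyl]-4-oxo-4H-chromen-3-yl}oxy)phenyl]propanoate F2. Saponification (LiOH, THF/H2O, 0 °C) should give (3S)-3-[3,5-bis(benzyloxy)phenoxy]-3-[4-({5,7-bis(benzyloxy)-2-[4-(benzyloxy)phenyl]-4-oxo-4H-chromen-3-yl}oxy)phenyl]propanoic acid F3. Intramolecular Friedel–Crafts acylation (trifluoroacetic anhydride, CH2Cl2, 0 °C) onto either of the two equivalent positions ortho to the ether oxygen should close the ring, and the route is rejoined at 20.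

2. Step 4. The hindered, delocalised 3-oxido group may be too poor a nucleophile for the substitution, and the flavonolate may degrade oxidatively during prolonged heating. Fallback: copper-catalysed Ullmann-type C–O coupling of 6 with 4-iodobenzaldehyde (CuI, picolinic acid, K3PO4, DMSO, 90 °C, argon), which leaves the route at 6 and comes back at 8; no new compound arises (F0).

3. Step 11. Over-reduction may occur by hydrogenolytic opening of the flavanone pyranone ring at the benzylic C2–O1 bond, or the chelated 5-benzyl ethers may cleave incompletely. Fallback: non-reductive Lewis-acid debenzylation of 20 with BCl3 and pentamethylbenzene as benzyl-cation scavenger (CH2Cl2, −78 °C), which gives 21 directly; no new compound arises (F0).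

**Further compounds**

F1 | step 10 | ethyl (3R)-3-[4-({5,7-bis(benzyloxy)-2-[4-(benzyloxy)phenyl]-4-oxo-4H-chromen-3-yl}oxy)phenyl]-3-hydroxypropanoate | CCOC(=O)C[C@H](c1ccc(Oc2c(-c3ccc(OCc4ccccc4)cc3)oc3cc(OCc4ccccc4)cc(OCc4ccccc4)c3c2=O)cc1)O
F2 | step 10 | ethyl (3S)-3-[3,5-bis(benzyloxy)phenoxy]-3-[4-({5,7-bis(benzyloxy)-2-[4-(benzyloxy)phenyl]-4-oxo-4H-chromen-3-yl}oxy)phenyl]propanoate | CCOC(=O)C[C@@H](c1ccc(Oc2c(-c3ccc(OCc4ccccc4)cc3)oc3cc(OCc4ccccc4)cc(OCc4ccccc4)c3c2=O)cc1)Oc1cc(OCc2ccccc2)cc(OCc2ccccc2)c1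
F3 | step 10 | (3S)-3-[3,5-bis(benzyloxy)phenoxy]-3-[4-({5,7-bis(benzyloxy)-2-[4-(benzyloxy)phenyl]-4-oxo-4H-chromen-3-yl}oxy)phenyl]propanoic acid | OC(=O)C[C@@H](c1ccc(Oc2c(-c3ccc(OCc4ccccc4)cc3)oc3cc(OCc4ccccc4)cc(OCc4ccccc4)c3c2=O)cc1)Oc1cc(OCc2ccccc2)cc(OCc2ccccc2)c1
F0 | step 4 | none | none
F0 | step 11 | none | none
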